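**Plan**
Numbering: ring C1 (C=O), C2=C3, C4 (CHOH), C5 (C(OH)R), C6 (CH2); chain C1'–C17'. The enabling feature is the run C1(=O)–C2H=C3H–C4H(OH). C2 carries nothing and C1/C3 stand 1,3, so the enone is the ring-opened, two-electron-oxidised form of a cyclopropanol C1(OH)–C2H2–C3H.
Retrosynthesis: (i) re-tie C1–C3, which shrinks the cyclohexenone to the cyclopentane C1–C3–C4–C5–C6 of a bicyclo[3.1.0]hexane-1,3,4-triol; (ii) cut C1–C2 and C2–C3 (CH2 dianion plus α,β-epoxy ketone, whose C4–O bond survives as the C4 hydroxyl); (iii) remove the epoxide O; (iv) cut C5–C1'; (v) cut C11'–C12'.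
Forward: C6 + C11 chain coupling, terminal iodide, 1,2-addition to a purchased cyclopentenone, epoxide, ketone, cyclopropane. The oxidative strain-release ring expansion 5 → 6 comes last, with no protecting group on the diol.
Stereochemistry: the OTBS carbon of commercial (R)-4-silyloxycyclopentenone sets C5 (anti addition). The C5 hydroxyl sets C4 (directed epoxidation, cis). The control centre is then oxidised to the C1 carbonyl. The 14'E alkene is bought with (E)-hex-3-en-1-ol.

Key step: step 9

Remark: the SMILES decodes to (4R,5S), i.e. a cis-diol, with an (E)-heptadec-14-en-1-yl chain. The remote alkene rules out free carbenes, OsO4, peracids and hydrogenation once the chain is on.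

Step 1
Reactants: 1 (E)-hex-3-en-1-ol
Product: 2 (E)-hex-3-en-1-yl 4-methylbenzenesulfonate
Conditions: TsCl, Et3N, DMAP (cat.), CH2Cl2, 0 °C → rt
Reagents that add atoms: 4-toluenesulfonyl chloride, Cc1ccc(cc1)S(=O)(=O)Cl
Why: Standard sulfonylation of a primary alcohol (tosylate formation) makes the leaving group without touching the E-alkene, whose geometry is bought with 1.

Step 2
Reactants: 2 (E)-hex-3-en-1-yl 4-methylbenzenesulfonate; 3 11-bromoundec-1-ene
Product: 5 (14E)-heptadeca-1,14-diene, via undec-10-enylmagnesium bromide 4 (not isolated)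
Conditions: 3, Mg, THF, rt → 40 °C; then 2, Li2CuCl4 (3 mol %), THF, −20 °C → rt
Reagents that add atoms: none
Why: Kochi-type copper-catalysed sp3–sp3 cross-coupling of a primary alkyl Grignard reagent with a primary tosylate joins C11'–C12' and should leave both alkenes and the E geometry untouched, because the homoallylic partner serves as the electrophile and never becomes an organometallic.

Step 3
Reactants: 5 (14E)-heptadeca-1,14-diene
Product: 7 (3E)-17-iodoheptadec-3-ene, via alkylzirconocene chloride 6 (not isolated)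
Conditions: Cp2Zr(H)Cl (1.05 equiv), THF, rt; then I2, 0 °C
Reagents that add atoms: iodine, II
Why: Hydrozirconation–iodination works here because the Schwartz reagent adds much faster to the monosubstituted than to the 1,2-disubstituted alkene, places Zr on the terminal carbon, and the C–Zr bond is then cleaved by iodine to the primary iodide.

Step 4
Reactants: 7 (3E)-17-iodoheptadec-3-ene; 8 (4R)-4-[(tert-butyldimethylsilyl)oxy]cyclopent-2-en-1-one
Product: 11 (1S,4R)-4-[(tert-butyldimethylsilyl)oxy]-1-[(14E)-heptadec-14-en-1-yl]cyclopent-2-en-1-ol (OH cis to OTBS), via alkyllithium 9 (not isolated), via alkylcerium dichloride 10 (not isolated)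
Conditions: t-BuLi (2.1 equiv), Et2O–pentane, −78 °C; CeCl3 (anhydrous), THF, −78 °C; then 8, −78 °C; aq NH4Cl
Reagents that add atoms: none
Why: Lithium–iodine exchange, transmetalation and organocerium 1,2-addition give a weakly basic nucleophile that should avoid enolisation and β-elimination of the silyloxy group and should attack the carbonyl on the face opposite to OTBS, which sets C5 (1S, OH cis to OTBS); the minor epimer is removed here by chromatography.

Step 5
Reactants: 11 (1S,4R)-4-[(tert-butyldimethylsilyl)oxy]-1-[(14E)-heptadec-14-en-1-yl]cyclopent-2-en-1-ol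
Product: 12 (1R,2S,4R,5S)-4-[(tert-butyldimethylsilyl)oxy]-2-[(14E)-heptadec-14-en-1-yl]-6-oxabicyclo[3.1.0]hexan-2-ol (OH, epoxide O and OTBS on one face)
Conditions: VO(acac)2 (5 mol %), t-BuOOH (decane), CH2Cl2, 0 °C → rt
Reagents that add atoms: tert-butyl hydroperoxide, CC(C)(C)OO
Why: Vanadium-catalysed hydroxyl-directed epoxidation of an allylic alcohol delivers oxygen to the ring alkene from the face of the tertiary OH, which sets the C4–O bond cis to C5–OH, and leaves the remote undirected E-alkene alone.

Step 6
Reactants: 12 (1R,2S,4R,5S)-4-[(tert-butyldimethylsilyl)oxy]-2-[(14E)-heptadec-14-en-1-yl]-6-oxabicyclo[3.1.0]hexan-2-ol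
Product: 13 (1R,2S,4R,5R)-2-[(14E)-heptadec-14-en-1-yl]-6-oxabicyclo[3.1.0]hexane-2,4-diol
Conditions: TBAF, THF, 0 °C → rt
Reagents that add atoms: none
Why: Fluoride-induced silyl ether cleavage is safe here because both oxygens sit on the epoxide face, so backside attack on the epoxide (Payne rearrangement) is geometrically excluded.

Step 7
Reactants: 13 (1R,2S,4R,5R)-2-[(14E)-heptadec-14-en-1-yl]-6-oxabicyclo[3.1.0]hexane-2,4-diol
Product: 14 (1S,4S,5R)-4-[(14E)-heptadec-14-en-1-yl]-4-hydroxy-6-oxabicyclo[3.1.0]hexan-2-one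
Conditions: Dess–Martin periodinane, CH2Cl2, 0 °C → rt
Reagents that add atoms: none
Why: Dess–Martin oxidation converts the only secondary alcohol into the future C1 ketone under nearly neutral conditions (no retro-aldol of the β-hydroxy ketone), the tertiary alcohol cannot react, and the control centre is erased after it has done its work.

Step 8
Reactants: 14 (1S,4S,5R)-4-[(14E)-heptadec-14-en-1-yl]-4-hydroxy-6-oxabicyclo[3.1.0]hexan-2-one
Product: 16 (1R,3S,4R,5R)-3-[(14E)-heptadec-14-en-1-yl]bicyclo[3.1.0]hexane-1,3,4-triol (C3–OH and C4–OH cis, cyclopropane CH2 on the other face), via iodozinciomethyl carbinolate 15 (not isolated)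
Conditions: CH2(ZnI)2 (3 equiv, stock solution in THF made beforehand from CH2I2, Zn, cat. PbCl2), THF, 0 °C → rt; sat. aq NH4Cl
Reagents that add atoms: bis(iodozincio)methane, I[Zn]C[Zn]I
Why: This is the known cyclopropanol synthesis from α,β-epoxy ketones and a gem-dizinc reagent: the first C–Zn bond should add to C1=O opposite to the epoxide oxygen, the second then displaces the C3–O bond from the back (3-exo-tet, inversion at C3), so the cis-fused cyclopropanol forms on the lower face while the untouched C4–O bond appears as the C4 hydroxyl cis to C5–OH, one further equivalent being spent on the free OH.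

Step 9
Reactants: 16 (1R,3S,4R,5R)-3-[(14E)-heptadec-14-en-1-yl]bicyclo[3.1.0]hexane-1,3,4-triol
Product: 18 (4R,5S)-5-[(14E)-heptadec-14-en-1-yl]-4,5-dihydroxycyclohex-2-en-1-one, via 3-chloroketone 17 (not isolated)
Conditions: FeCl3 (2.2 equiv), pyridine (1.1 equiv), DMF, 0 °C → rt; then NaOAc, MeOH, rt
Reagents that add atoms: none
Why: Fe(III) binds the cyclopropanol oxygen and takes one electron, the cyclopropyloxy radical undergoes β-scission of the C1–C3 zero bridge (release of cyclopropane strain, formation of C1=O and of a secondary C3 radical inside a six-membered ring), a second FeCl3 transfers chlorine to C3 to give 17, and acetate removes HCl by E1cB to leave the C2=C3 enone. The closest known reaction type is the FeCl3-mediated oxidative ring expansion of bicyclo[n.1.0]alkan-1-ols and their silyl ethers to 3-chlorocycloalkanones and 2-cycloalkenones (Saegusa ring expansion). No ring is closed: the ring C1–C2–C3–C4–C5–C6 arises because the bond shared by the five- and three-membered rings is cut, so that C2 ends up inserted between C1 and C3. No lasting stereocentre is made (the C3–Cl centre of 17 forms unselectively and is erased), and C4 and C5 keep their configuration because no bond to them is touched. The step needs endocyclic rather than exocyclic C–C scission, secured by secondary versus primary radical stability and by the reversibility of the exocyclic opening (Dowd–Beckwith manifold), and it needs loss of chloride from C3 rather than hydroxide from C5, secured by the leaving-group difference under a base as weak as acetate. DMF and pyridine damp Lewis and Brønsted acidity so that ionisation of the cyclopropylcarbinyl C4–OH should stay slower than electron transfer, and the remote 14'E alkene is out of reach of the C3 radical.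

**Compound list**
1 | (E)-hex-3-en-1-ol | CC/C=C/CCO | starting material
2 | (E)-hex-3-en-1-yl 4-methylbenzenesulfonate | CC/C=C/CCOS(=O)(=O)c1ccc(C)cc1 | intermediate
3 | 11-bromoundec-1-ene | C=CCCCCCCCCCBr | starting material
4 | undec-10-en-1-ylmagnesium bromide | C=CCCCCCCCCC[Mg]Br | intermediate
5 | (14E)-heptadeca-1,14-diene | CC/C=C/CCCCCCCCCCCC=C | intermediate
6 | chlorobis(cyclopentadienyl)[(14E)-heptadec-14-en-1-yl]zirconium (Cp drawn σ-bound) | CC/C=C/CCCCCCCCCCCCC[Zr](Cl)(C1C=CC=C1)C1C=CC=C1 | intermediate
7 | (3E)-17-iodoheptadec-3-ene | CC/C=C/CCCCCCCCCCCCCI | intermediate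
8 | (4R)-4-[(tert-butyldimethylsilyl)oxy]cyclopent-2-en-1-one | O=C1C=C[C@H](O[Si](C)(C)C(C)(C)C)C1 | starting material
9 | [(14E)-heptadec-14-en-1-yl]lithium | CC/C=C/CCCCCCCCCCCCC[Li] | intermediate
10 | dichloro[(14E)-heptadec-14-en-1-yl]cerium | CC/C=C/CCCCCCCCCCCCC[Ce](Cl)Cl | intermediate
11 | (1S,4R)-4-[(tert-butyldimethylsilyl)oxy]-1-[(14E)-heptadec-14-en-1-yl]cyclopent-2-en-1-ol | CC/C=C/CCCCCCCCCCCCC[C@@]1(O)C=C[C@H](O[Si](C)(C)C(C)(C)C)C1 | intermediate
12 | (1R,2S,4R,5S)-4-[(tert-butyldimethylsilyl)oxy]-2-[(14E)-heptadec-14-en-1-yl]-6-oxabicyclo[3.1.0]hexan-2-ol | CC/C=C/CCCCCCCCCCCCC[C@@]1(O)[C@@H]2O[C@@H]2[C@H](O[Si](C)(C)C(C)(C)C)C1 | intermediate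
13 | (1R,2S,4R,5R)-2-[(14E)-heptadec-14-en-1-yl]-6-oxabicyclo[3.1.0]hexane-2,4-diol | CC/C=C/CCCCCCCCCCCCC[C@@]1(O)[C@@H]2O[C@@H]2[C@H](O)C1 | intermediate
14 | (1S,4S,5R)-4-[(14E)-heptadec-14-en-1-yl]-4-hydroxy-6-oxabicyclo[3.1.0]hexan-2-one | CC/C=C/CCCCCCCCCCCCC[C@@]1(O)[C@@H]2O[C@@H]2C(=O)C1 | intermediate
15 | C1 adduct of 14: iodozinc alkoxides at C1 and C5, CH2ZnI on the face of C1 opposite to the intact epoxide | CC/C=C/CCCCCCCCCCCCC[C@@]1(O[Zn]I)[C@@H]2O[C@@H]2[C@@](O[Zn]I)(C[Zn]I)C1 | intermediate
16 | (1R,3S,4R,5R)-3-[(14E)-heptadec-14-en-1-yl]bicyclo[3.1.0]hexane-1,3,4-triol | CC/C=C/CCCCCCCCCCCCC[C@@]1(O)[C@H](O)[C@H]2C[C@@]2(O)C1 | intermediate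
17 | (4S,5S)-3-chloro-5-[(14E)-heptadec-14-en-1-yl]-4,5-dihydroxycyclohexan-1-one (both C3 epimers) | CC/C=C/CCCCCCCCCCCCC[C@]1(O)CC(=O)CC(Cl)[C@H]1O | intermediate
18 | (4R,5S)-5-[(14E)-heptadec-14-en-1-yl]-4,5-dihydroxycyclohex-2-en-1-one | CC/C=C/CCCCCCCCCCCCC[C@]1(O)CC(=O)C=C[C@H]1O | target

Total steps: 9. Longest linear sequence: 9 steps (1 or 3 → 18).

**Steps most likely to fail**

Step 9. The free cyclopropylcarbinyl C4 hydroxyl may ionise under the acidic iron medium, giving heterolytic fragmentation with loss of the C4 oxygen. The triol may tie up iron and slow electron transfer. The product may dehydrate and aromatise during the elimination.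
The fallback drops the protecting-group-free endgame and runs the ring expansion on the fully masked classical substrate. It sets out from 16 and comes back at 18.
- Exhaustive silylation with N-(trimethylsilyl)imidazole gives the tris(trimethylsilyl) ether F1.
- FeCl3 in DMF gives the 3-chloroketone bis(trimethylsilyl) ether F2.
- Sodium acetate gives the bis(trimethylsilyl) enone F3.
- Buffered HF·pyridine at 0 °C frees 18 under non-basic conditions. Partial loss of trimethylsilyl groups on the way is harmless.

Step 8. The gem-dizinc reagent may attack the carbonyl face on the epoxide side, giving an adduct that cannot close. The zinc aldolate may open by retro-aldol, or simple methyl carbinol formation may prevail.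
The fallback builds the oxycyclopropane from an enol ether instead. It sets out from 14 and comes back at 18.
- Organoselenium-mediated reductive cleavage of the Cα–O bond (PhSeSePh, NaBH4, EtOH) gives (3S,4R)-3-[(14E)-heptadec-14-en-1-yl]-3,4-dihydroxycyclopentan-1-one F4.
- 2,2-Dimethoxypropane/PPTS gives the acetonide ketone F5.
- LDA with TMSCl as internal quench at −78 °C deprotonates the CH2 remote from the quaternary carbon and gives the trimethylsilyl enol ether F6.
- One equivalent of Et2Zn/CH2I2 (Furukawa variant of the Simmons–Smith reaction, in which the enol ether outruns the chain alkene) gives the silyloxycyclopropane F7.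
- FeCl3/DMF gives the chloroketone acetonide F8, and sodium acetate gives the enone acetonide F9.
- Aqueous trifluoroacetic acid at 0 °C gives 18.

Step 4. Facial selectivity may be poor because the controlling centre is 1,3 to the carbonyl. Any epimer carried on becomes the enantiomer after step 7. Some β-elimination of the silyloxy group may also occur.
The fallback installs the epoxide before the chain, so that two groups shield the same face. It sets out from 8 and comes back at 12.
- Luche reduction gives (1S,4R)-4-[(tert-butyldimethylsilyl)oxy]cyclopent-2-en-1-ol F10.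
- Hydroxyl-directed epoxidation with mCPBA (no chain alkene is present yet) gives the all-cis epoxy alcohol F11.
- Dess–Martin oxidation gives the epoxy ketone F12, in which the neighbouring epoxide and the OTBS group block one face.
- Organocerium 10 then adds from the open face and gives 12 directly, replacing steps 4 and 5.

**Further compounds**
F1 | step 9 | tris(trimethylsilyl) ether of 16 | CC/C=C/CCCCCCCCCCCCC[C@@]1(O[Si](C)(C)C)[C@H](O[Si](C)(C)C)[C@H]2C[C@@]2(O[Si](C)(C)C)C1
F2 | step 9 | 3-chloroketone bis(trimethylsilyl) ether (both C3 epimers) | CC/C=C/CCCCCCCCCCCCC[C@]1(O[Si](C)(C)C)CC(=O)CC(Cl)[C@H]1O[Si](C)(C)C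
F3 | step 9 | bis(trimethylsilyl) ether of 18 | CC/C=C/CCCCCCCCCCCCC[C@]1(O[Si](C)(C)C)CC(=O)C=C[C@H]1O[Si](C)(C)C
F4 | step 8 | (3S,4R)-3-[(14E)-heptadec-14-en-1-yl]-3,4-dihydroxycyclopentan-1-one | CC/C=C/CCCCCCCCCCCCC[C@@]1(O)[C@H](O)CC(=O)C1
F5 | step 8 | acetonide of F4 (cis-fused dioxolane) | CC/C=C/CCCCCCCCCCCCC[C@]12CC(=O)C[C@H]1OC(C)(C)O2
F6 | step 8 | trimethylsilyl enol ether of F5, C=C toward the CH(O) carbon | CC/C=C/CCCCCCCCCCCCC[C@]12CC(O[Si](C)(C)C)=C[C@H]1OC(C)(C)O2
F7 | step 8 | silyloxycyclopropane from F6, CH2 on the face opposite to the dioxolane | CC/C=C/CCCCCCCCCCCCC[C@]12C[C@]3(O[Si](C)(C)C)C[C@@H]3[C@H]1OC(C)(C)O2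
F8 | step 8 | 3-chloroketone acetonide (both C3 epimers) | CC/C=C/CCCCCCCCCCCCC[C@]12CC(=O)CC(Cl)[C@H]1OC(C)(C)O2
F9 | step 8 | acetonide of 18 | CC/C=C/CCCCCCCCCCCCC[C@]12CC(=O)C=C[C@H]1OC(C)(C)O2
F10 | step 4 | (1S,4R)-4-[(tert-butyldimethylsilyl)oxy]cyclopent-2-en-1-ol (cis) | O[C@@H]1C=C[C@H](O[Si](C)(C)C(C)(C)C)C1
F11 | step 4 | 4-[(tert-butyldimethylsilyl)oxy]-6-oxabicyclo[3.1.0]hexan-2-ol, OH, epoxide O and OTBS on one face | O[C@@H]1[C@@H]2O[C@@H]2[C@H](O[Si](C)(C)C(C)(C)C)C1
F12 | step 4 | 4-[(tert-butyldimethylsilyl)oxy]-6-oxabicyclo[3.1.0]hexan-2-one, epoxide O and OTBS cis | O=C1[C@@H]2O[C@@H]2[C@H](O[Si](C)(C)C(C)(C)C)C1
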